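You are asked how steeply the early rate answers to J around the west charge, and what share of Q has become L in the south-east flask at the late time.

| flask | Q | J | time |
|---|---|---|---|
| west | 0.400 M | 0.320 M |  |
| south | 0.400 M | 0.640 M |  |
| south-east | 0.400 M | 0.320 M | 41 min |

- west run (time / min: [L] / M): 0.28: 0.0135; 0.53: 0.0239; 1.0: 0.0392; 1.9: 0.0560; 3.6: 0.0730; 6.9: 0.0803
- south run (time / min: [L] / M): 0.28: 0.0387; 0.53: 0.0606; 1.0: 0.0919; 1.9: 0.1241; 3.6: 0.1462; 6.9: 0.1620

(scatter of a reading: 0.002 M)

- reaction order in [J] at the outset, round the charge of the west run, defined at two percent of the Q turned into L
- L in the south-east run at 41 min, as a share of the Q charged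

- Overall: Q + J -> L.
- Constant volume, constant temperature.
- "The second partner" is J.
- An order is taken over about fifteen percent of the charge, up and down.

Start from two extreme flasks, with Q held near its charge. If the rate went with J to the first power (pseudo-first-order), the south run, with twice the J of the west run, would start 2 times as fast. If it went with J squared, the factor would be 4. At 0.28 min the reading of L in the south run over that in the west run is 2.87, which is more than the first factor and less than the second, so the real flask lies between.

So let both parts run side by side. One concentration then ranks them: the crossover concentration, the J at which the two parts of the rate are equal, read here as 0.418 M. Well below it the order nears one; well above it, two. The order at a given J is one plus J/(J + crossover), which by my reckoning gives 1.43 at the west charge, lower than the forecast's 1.65.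

The south-east flask has the west charge, and the last west reading is 20.1 % of the Q charged, so I would take about that share. The forecast says 21.5 %, on these grounds: “Plateaus proportional to J, with faster decay at high J, suggest a dying active species or an equilibrium”.

The flask gives 1.4 and 20.3 %, from these steps:

    Q + J → L (0.3408 /M/min)
    Q + 2 J → L + J (0.4572 /M²/min)
    J → Jo (0.3114 /min)
    2 Q → Vo (0.2796 /M/min)

At equal L made, the south rate is 2.8 times the west rate. The crossover I read from one ratio of scattered readings, 0.418 M, gave me the order 1.43 at the west charge, a reckoning that counts no loss of J, beside the flask's 1.4. For the south run, that reading multiplies the west rate of 0.054 M/min by 2(crossover + south J)/(crossover + west J), which gives 0.155 M/min, and that run's rate stands at 0.15 M/min.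

(The numbers in the tables were computed from invented constants, and the scatter is random.)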